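Do not read a rate that falls at steady selectivity as a dead catalyst before you have counted what the solid can pay for.

- cedar: Qa 0.50 M; Qb 0.50 M; Qf 1.5 M; Qd 5 mM; run made earlier
- flask: Qa 0.50 M; Qf 1.00 M; Qd 5.0 mM; Qb 0.50 M; time 3.0 h

cedar run (percent of the Qa and Qb together charged)

| time / min | Qh / % | Qb / % |
|---|---|---|
| 4.00 | 1.2 | 49.0 |
| 8.00 | 3.4 | 48.0 |
| 12.0 | 5.2 | 46.4 |
| 20.0 | 8.9 | 42.8 |
| 30.0 | 13.8 | 39.1 |
| 50.0 | 17.3 | 36.4 |

(each reading ± 0.3 percentage points)

- Qd is single-handed; Qa and Qb are mirror images of each other, charged as a racemate, each of them at the stated concentration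
- Qf is a solid; its amount is given per volume of the solution
- the earlier runs were read with a standard deviation of 0.3 percentage points
- at the start none of Qf is in solution
- the reaction counts as stopped when no species that holds the Qa and Qb together changes by six tenths of a point or more over the second half of the time

- why nothing more happens at 3.0 h, or that something still does (for what has run out or reacted, a solid counts together with what of it has only dissolved) (no working catalyst is left / Qc has run out first / forward and back rates have come level / it is still moving / all of Qa has reacted)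
- Qh at 3.0 h, in percent of the Qa and Qb together charged
- Qb at 3.0 h, in percent of the Qa and Qb together charged
- Qj at 3.0 h, in percent of the Qa and Qb together charged

1. Count turnovers of the solid. In cedar, Qa and Qb together are 1.00 M, so the last reading of Qh, 17.3% at 50.0 min, means 0.173 M of Qh against 1.5 M of Qf charged. Call η the Qf yield, the moles of Qh made per mole of Qf charged at fixed Qd: η = 11.5%.

2. Set the upper bound. Assume that less solid gives no more Qh at equal Qd, and take cedar's reading of 17.3% as the estimated ceiling on Qh in this flask.

3. Set the lower bound. Cedar's Qh gains 4.9 percentage points from 20.0 min to 30.0 min, but 3.5 points in the longer stretch after it. Scale the reading at that bend by the Qf charges: 9.20%.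

4. Tighten. My own reckoning applies η to 1.00 M of Qf and gives Qh 11.5%. Scaling cedar's Qb loss the same way gives Qb 40.9%.

5. Place the forecast: no working catalyst is left; Qh 14.6%, Qb 38.6%, Qj 11.4%. Its ground: “Both enantiomers slow by a common factor, so the likeliest cause is catalyst death.” Its Qh lies inside the bracket, higher than my value.

6. Read the flask: Qc has run out first; Qh 11.9%, Qb 40.6%, Qj 6.83%.

    Qa ⇌ Qb (k = 0.133 min⁻¹)
    Qc → Qg (k = 0.215 min⁻¹)
    Qc + Qd + Qb → Qd + Qj (k = 15.3 M⁻² min⁻¹)
    Qc + Qd + Qa → Qd + Qh (k = 27.0 M⁻² min⁻¹)
    2 Qc → Qe (k = 1.36 M⁻¹ min⁻¹)
    Qf ⇌ Qc, rate k6*(cs6 - [Qc]) while solid is left; crystals form when [Qc] > cs6 (solubility = 0.260 M, k = 0.232 min⁻¹)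

The running short of Qf is the main reason for the stop: this flask converts 18.7% of Qa and Qb together, and the run without that shortage converts 79.1%. At 3.00 h, Qd stands at 100% of its charge and Qf at 0% of its own. The flask's η is 11.9%. The neighbour flask, with 0.013 M of Qd and the same Qf, also ends with Qf at 0%, and its η is 22.7%.

The earlier runs and the new flask were generated by integration for an exercise, and the scatter is random.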